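**Retrosynthetic overview**

- Sauriol A (16) comes from its bis-acetonide 15 by ketal hydrolysis. Both benzene rings are bought; the only rings made are the two dioxole ketals (step 1), which the last step opens again.
- 15 is cut at C1–C7 and C1'–C7' (lignan numbering: ring C1–C6, benzylic C7, methine C8, methyl C9). Two arynes 13, generated from bromide 4, are captured by the two CH2–Mg ends of the C2-symmetric bis-Grignard 11.
- Feature used: on each ring C7 sits on C1, flanked by H at C2 and C6, meta to the oxygens on C3 and C5 and para to the oxygen on C4. This is the position a nucleophile takes when it adds to an aryne with an alkoxy group beside the triple bond (benzodioxole C6, C5, C4 = lignan C1, C2, C3).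
- 11 comes from dibromide 10, diol 8 and bis-imide 7; the C8–C8' bond and both stereocentres arise from oxidative dimerisation of the (R)-benzyloxazolidinone propionimide 5.
- 4 comes from 3-methoxycatechol 1 by ketalisation with 2 and bromination.

Key step: step 8

Remark on the chemistry: NBS is taken to brominate 3 at C5; a 6- or 7-bromo isomer formed alongside need not be removed, because every monobromide of 3 leads through an oxygen-flanked aryne to the same C6-alkylated product in step 8.
Remark on the reagents: LiN(iPr)2 and lithium 2,2,6,6-tetramethylpiperidide are used as preformed stock solutions.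

**Route**

Step 1
Reactants: 1 3-methoxycatechol (3-methoxybenzene-1,2-diol); 2 2,2-dimethoxypropane
Product: 3 4-methoxy-2,2-dimethyl-1,3-benzodioxole
Conditions: p-TsOH·H2O (cat.), toluene, reflux, MeOH removed over 4 Å molecular sieves
Reagents that add atoms: none
Why: Acid-catalysed transketalisation of the catechol, driven by removal of methanol, should close the five-membered isopropylidene ketal while the aryl methyl ether stays inert.

Step 2
Reactants: 3 4-methoxy-2,2-dimethyl-1,3-benzodioxole
Product: 4 5-bromo-4-methoxy-2,2-dimethyl-1,3-benzodioxole
Conditions: NBS (1.0 equiv), MeCN, 0 °C → rt, dark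
Reagents that add atoms: N-bromosuccinimide, O=C1CCC(=O)N1Br
Why: Electrophilic aromatic bromination of the trialkoxyarene should stop after one substitution at C5, which is ortho to OMe and para to the dioxole oxygen O1, because the monobromide is deactivated toward a second attack.

Step 3
Reactants: 5 (R)-4-benzyl-3-propionyl-1,3-oxazolidin-2-one (two molecules)
Product: 7 (4R,4'R)-3,3'-[(2S,3S)-2,3-dimethylbutanedioyl]bis(4-benzyl-1,3-oxazolidin-2-one), via lithium Z-enolate 6 (not isolated)
Conditions: LiN(iPr)2 (1.1 equiv), THF, −78 °C; then CuCl2 (1.2 equiv), DMF, −78 °C → rt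
Reagents that add atoms: none
Why: In this oxidative enolate homocoupling, divalent copper oxidises the chelated Z-enolate and the two α-carbons join on the face opposite the C4 benzyl group of each (R)-auxiliary, which should set both new centres as S; minor diastereomers are removed by chromatography or crystallisation.

Step 4
Reactants: 7 (4R,4'R)-3,3'-[(2S,3S)-2,3-dimethylbutanedioyl]bis(4-benzyl-1,3-oxazolidin-2-one)
Product: 8 (2S,3S)-2,3-dimethylbutane-1,4-diol
Conditions: LiBH4, MeOH (additive), THF, 0 °C → rt; then sat. aq NH4Cl
Reagents that add atoms: none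
Why: Reductive cleavage of N-acyloxazolidinones by LiBH4 should deliver both primary alcohols and release the recoverable auxiliary without epimerising the α-stereocentres.

Step 5
Reactants: 8 (2S,3S)-2,3-dimethylbutane-1,4-diol
Product: 9 (2S,3S)-2,3-dimethylbutane-1,4-diyl dimethanesulfonate
Conditions: MsCl (2.4 equiv), Et3N, CH2Cl2, 0 °C
Reagents that add atoms: methanesulfonyl chloride, CS(=O)(=O)Cl
Why: Mesylation of both primary hydroxyls is fast at 0 °C, so both are capped before a monomesylate can cyclise to the tetrahydrofuran, a closure that direct bromination of a 1,4-diol risks.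

Step 6
Reactants: 9 (2S,3S)-2,3-dimethylbutane-1,4-diyl dimethanesulfonate
Product: 10 (2S,3S)-1,4-dibromo-2,3-dimethylbutane
Conditions: LiBr (excess), acetone, reflux
Reagents that add atoms: lithium bromide, [Li+].[Br-]
Why: Finkelstein-type SN2 displacement of the primary mesylates by bromide leaves the stereocentres, which are β to the reacting carbons, untouched.

Step 7
Reactants: 10 (2S,3S)-1,4-dibromo-2,3-dimethylbutane
Product: 11 (2S,3S)-2,3-dimethylbutane-1,4-diylbis(magnesium bromide), as a titrated THF solution used directly
Conditions: Mg turnings (excess, I2-activated), THF, slow addition, 25–40 °C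
Reagents that add atoms: magnesium, [Mg]
Why: Grignard formation by magnesium insertion into both primary C–Br bonds under dilution should outrun Wurtz coupling, and since radicals arise only at C1 and C4 the C2 and C3 stereocentres cannot scramble.

Step 8
Reactants: 11 (2S,3S)-2,3-dimethylbutane-1,4-diylbis(magnesium bromide); 4 5-bromo-4-methoxy-2,2-dimethyl-1,3-benzodioxole (two molecules react, 3 equiv used)
Product: 15 6,6'-[(2R,3R)-2,3-dimethylbutane-1,4-diyl]bis(4-methoxy-2,2-dimethyl-1,3-benzodioxole), via aryllithium 12 (not isolated), via aryne 13 (not isolated), via bis(arylmagnesium bromide) 14 (not isolated)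
Conditions: 11 and 4 in THF, −78 °C; lithium 2,2,6,6-tetramethylpiperidide (3.2 equiv) added slowly; −78 °C → 0 °C; then H2O
Reagents that add atoms: none
Why: The hindered lithium amide removes C6–H, the only hydrogen ortho to bromine in 4, and aryllithium 12 expels LiBr to give aryne 13; each CH2–Mg end of 11 then adds across the strained triple bond (aryne carbomagnesiation), forming C1–C7 and C1'–C7' and leaving the arylmagnesium centres of 14 on lignan C2 and C2', which water protonates. The closest known reaction type is the meta-selective addition of primary alkyl Grignard and alkyllithium reagents to 3-alkoxyarynes generated from haloarenes with lithium amides, here run twice on one reagent. No ring is closed and no stereocentre is created; the two existing centres lie β to magnesium and are configurationally inert, and the descriptor changes from S to R only because the CIP priorities change. The step needs regioselectivity across each aryne, and the methoxy group on lignan C3 beside the triple bond secures it: its inductive pull distorts the aryne so that C1 is the flatter, more electrophilic terminus and the developing negative charge at C2 is stabilised. The primary alkylmagnesium should outcompete the arylmagnesium centres of 14 for the aryne because each of those is flanked by OMe and the new benzylic carbon, and the hindered amide and its amine do not add.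

Step 9
Reactants: 15 6,6'-[(2R,3R)-2,3-dimethylbutane-1,4-diyl]bis(4-methoxy-2,2-dimethyl-1,3-benzodioxole)
Product: 16 sauriol A, 5,5'-[(2R,3R)-2,3-dimethylbutane-1,4-diyl]bis(3-methoxybenzene-1,2-diol)
Conditions: 3 M aq HCl, MeOH, 60 °C, degassed, under Ar
Reagents that add atoms: none
Why: Acid-catalysed ketal hydrolysis should release both catechols and acetone, while the aryl methyl ethers and the alkyl stereocentres are stable to aqueous HCl and exclusion of air protects the catechols from oxidation.

**Compound list**

1 | 3-methoxycatechol (3-methoxybenzene-1,2-diol) | COc1cccc(O)c1O | starting material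
2 | 2,2-dimethoxypropane | COC(C)(C)OC | starting material
3 | 4-methoxy-2,2-dimethyl-1,3-benzodioxole | COc1cccc2OC(C)(C)Oc12 | intermediate
4 | 5-bromo-4-methoxy-2,2-dimethyl-1,3-benzodioxole | COc1c(Br)ccc2OC(C)(C)Oc12 | intermediate
5 | (R)-4-benzyl-3-propionyl-1,3-oxazolidin-2-one | CCC(=O)N1[C@H](Cc2ccccc2)COC1=O | starting material
6 | lithium (Z)-1-[(R)-4-benzyl-2-oxo-1,3-oxazolidin-3-yl]prop-1-en-1-olate | C/C=C(\O[Li])N1[C@H](Cc2ccccc2)COC1=O | intermediate
7 | (4R,4'R)-3,3'-[(2S,3S)-2,3-dimethylbutanedioyl]bis(4-benzyl-1,3-oxazolidin-2-one) | O=C(N1[C@H](Cc2ccccc2)COC1=O)[C@@H](C)[C@H](C)C(=O)N1[C@H](Cc2ccccc2)COC1=O | intermediate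
8 | (2S,3S)-2,3-dimethylbutane-1,4-diol | OC[C@@H](C)[C@H](C)CO | intermediate
9 | (2S,3S)-2,3-dimethylbutane-1,4-diyl dimethanesulfonate | CS(=O)(=O)OC[C@@H](C)[C@H](C)COS(C)(=O)=O | intermediate
10 | (2S,3S)-1,4-dibromo-2,3-dimethylbutane | BrC[C@@H](C)[C@H](C)CBr | intermediate
11 | (2S,3S)-2,3-dimethylbutane-1,4-diylbis(magnesium bromide) | Br[Mg]C[C@@H](C)[C@H](C)C[Mg]Br | intermediate
12 | (5-bromo-4-methoxy-2,2-dimethyl-1,3-benzodioxol-6-yl)lithium | COc1c(Br)c([Li])cc2OC(C)(C)Oc12 | intermediate
13 | 5,6-didehydro-4-methoxy-2,2-dimethyl-1,3-benzodioxole (aryne) | COC1=C2OC(C)(C)OC2=CC#C1 | intermediate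
14 | {[(2R,3R)-2,3-dimethylbutane-1,4-diyl]bis(4-methoxy-2,2-dimethyl-1,3-benzodioxole-6,5-diyl)}bis(magnesium bromide) | COc1c([Mg]Br)c(C[C@@H](C)[C@H](C)Cc3cc4OC(C)(C)Oc4c(OC)c3[Mg]Br)cc2OC(C)(C)Oc12 | intermediate
15 | 6,6'-[(2R,3R)-2,3-dimethylbutane-1,4-diyl]bis(4-methoxy-2,2-dimethyl-1,3-benzodioxole) (sauriol A bis-acetonide) | COc1cc(C[C@@H](C)[C@H](C)Cc3cc4OC(C)(C)Oc4c(OC)c3)cc2OC(C)(C)Oc12 | intermediate
16 | sauriol A, 5,5'-[(2R,3R)-2,3-dimethylbutane-1,4-diyl]bis(3-methoxybenzene-1,2-diol) | COc1cc(C[C@@H](C)[C@H](C)Cc2cc(O)c(O)c(OC)c2)cc(O)c1O | target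

**Step count and risks**

Total step count: 9. Longest linear sequence: 7 steps (steps 3 to 9, from 5).

Steps most likely to fail:

1. Step 8. The lithium amide may exchange with C–Mg bonds to give a less basic magnesium amide, which would slow aryne generation. The liberated tetramethylpiperidine may protonate C–Mg ends that have not yet reacted. The arylmagnesium centres that build up may consume arynes. Each of these processes would stop the sequence after one arylation. The fallback replaces aryne capture by a palladium-catalysed Kumada–Corriu coupling; it sets out from 11 and comes back at 15. Commercial 5-bromo-2-hydroxy-3-methoxybenzaldehyde is subjected to Dakin oxidation (H2O2, aq NaOH) to give 5-bromo-3-methoxybenzene-1,2-diol F1. F1 is ketalised with 2 as in step 1 to 6-bromo-4-methoxy-2,2-dimethyl-1,3-benzodioxole F2, whose bromine already sits on lignan C1. F2 (2.2 equiv) is then coupled with both ends of 11 using PdCl2(dppf) (cat.) in THF at rt to 50 °C, which should give 15.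

2. Step 3. Facial control in the radical-type coupling of two enolates may be poor, and α-chlorination by CuCl2 or incomplete oxidation may compete, so that the (S,S) bis-imide would be a minor part of a diastereomer mixture. The fallback forms the C8–C8' bond by a stereospecific enolate alkylation; it sets out from 5 and comes back at 8. Enolate 6 is generated as in step 3 and alkylated at −78 °C with commercial ethyl (S)-2-(trifluoromethylsulfonyloxy)propanoate. SN2 inversion at the lactate carbon and auxiliary control at the enolate carbon should give ethyl (2S,3S)-4-[(R)-4-benzyl-2-oxo-1,3-oxazolidin-3-yl]-2,3-dimethyl-4-oxobutanoate F3. LiBH4 in THF then reduces imide and ester together to 8.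

3. Step 7. During magnesium insertion the mono-Grignard may close by intramolecular Wurtz coupling to a cyclobutane or couple intermolecularly, and the second insertion may stay incomplete, so the titre of the dimetallic reagent would be low. The fallback reverses the polarity so that no alkyl dimetal is needed; it sets out from 10 and comes back at 15, bypassing steps 7 and 8. 6-Bromo-4-methoxy-2,2-dimethyl-1,3-benzodioxole F2, made as in the fallback to step 8, is converted with Mg in THF into (7-methoxy-2,2-dimethyl-1,3-benzodioxol-5-yl)magnesium bromide F4. F4 (2.5 equiv) is coupled with both primary C–Br bonds of 10 under Li2CuCl4 catalysis (THF with N-methylpyrrolidone, 0 °C → rt) to give 15.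

**Further compounds**

F1 | step 8 | 5-bromo-3-methoxybenzene-1,2-diol | COc1cc(Br)cc(O)c1O
F2 | step 8 | 6-bromo-4-methoxy-2,2-dimethyl-1,3-benzodioxole | COc1cc(Br)cc2OC(C)(C)Oc12
F3 | step 3 | ethyl (2S,3S)-4-[(R)-4-benzyl-2-oxo-1,3-oxazolidin-3-yl]-2,3-dimethyl-4-oxobutanoate | CCOC(=O)[C@@H](C)[C@H](C)C(=O)N1[C@H](Cc2ccccc2)COC1=O
F4 | step 7 | (7-methoxy-2,2-dimethyl-1,3-benzodioxol-5-yl)magnesium bromide | COc1cc([Mg]Br)cc2OC(C)(C)Oc12
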